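The data were computed with constants of no real substance, noise included.

Compare the runs at one shared time, not curve by curve, and take from them the power of reagent concentration that they follow.

common to all: starting material 0.20 M; free catalyst 0.10 mM

|  | reagent | remark | time |
|---|---|---|---|
| alder | 0.40 M | run made earlier |  |
| cedar | 0.20 M | run made earlier |  |
| ash | 0.30 M | run made earlier |  |
| delta | 0.400 M | one stirred flow tank at steady state, fed with the mixture as stated, mean residence time 40.0 h |  |
| alpha | 0.400 M (fed, over 2.00 h) | all but reagent at the start; reagent goes in evenly over 2.00 h, the run ends at 4.0 h | 4.0 h |
| theta | 0.400 M | everything together in a closed stirred flask, run for 4.0 h | 4.0 h |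
| eta | 0.400 M | one stirred flow tank at steady state, fed with the mixture as stated, mean residence time 4.0 h |  |

- alder (time / h: target / %): 0.500: 5; 1.33: 18; 2.50: 26; 4.00: 32
- cedar (time / h: target / %): 0.200: 4; 0.417: 5; 1.00: 9; 2.50: 19
- ash (time / h: target / %): 0.667: 7; 1.33: 13; 2.00: 20; 2.50: 22

(readings scatter by 1.5 percentage points)

- the stated concentrations are those of everything mixed, before any reaction; amounts are the same in each set-up
- what was read earlier has a scatter of 1.5 percentage points, one standard deviation
- the feed brings no volume worth counting
- the earlier runs were made in a closed, stirred flask

- the set-up with the highest amount of target at the outlet or at the end, in percent of the starting material put in ("none" if the first two lie within 2 percentage points) (delta / alpha / theta / eta / none)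
- amount of target at the outlet or at the end, in percent of the starting material put in, delta
- amount of target at the outlet or at the end, in percent of the starting material put in, alpha
- amount of target at the outlet or at the end, in percent of the starting material put in, theta
- amount of target at the outlet or at the end, in percent of the starting material put in, eta

Read the tables at 2.50 h, where all three runs have a reading. Cedar, with c(reagent) = 0.20 M, gives 19%. Ash, with 0.30 M, gives 22%. Alder, with 0.40 M, gives 26%. So target rises with reagent, but slowly: alder has twice cedar's reagent and gives 1.37 times its target.

Alder against cedar gives n = 0.453, a reading with the scatter of its two points. This is the apparent order in reagent, the power of c(reagent) that target at one time follows.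

Now the last row of alder. Theta has alder's recipe and time, so I expect about 32% there. Alpha doses reagent evenly over 2.00 h. Counting the dose and not what reacts, the power n averages 1/(1+n) of its full value during dosing and the full value afterwards. Over 4.0 h that gives a factor 0.844, so I reckon alpha at 27.0%.

Alder still climbs from 26% to 32% in its last interval, and delta holds the mixture on average for 40.0 h, ten times theta's time. So I place delta above theta, without a number.

The forecast says otherwise. It names theta as best, with delta 20%, alpha 28%, theta 32.5% and eta 23%, and it reads the runs differently from n: “Early rates scale roughly with reagent.”

Delta gives 41.0%, the most of the set-ups, with theta at 30.1%, alpha at 28.0% and eta at 23.8%.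

    starting material + free catalyst ⇌ catalyst intermediate A (K = 1.30 M⁻¹, k = 0.780 M⁻¹ s⁻¹)
    reagent + catalyst intermediate A ⇌ catalyst intermediate B (K = 140 M⁻¹, k = 7.90 M⁻¹ s⁻¹)
    catalyst intermediate B → free catalyst + target (k = 0.412 s⁻¹)
    target + free catalyst ⇌ isomer of the product + free catalyst, rate k4*[free catalyst]*[target] forward; the back reaction follows from the equilibrium constant (K = 1.20, k = 1.05 M⁻¹ s⁻¹)
    free catalyst ⇌ dormant form (K = 0.384, k = 1.09 × 10⁻⁴ s⁻¹)

Left until 40.0 h, theta reaches 45.4% and alpha 45.4%, which is 4.4 percentage points more than the 41.0% of delta, whose mean residence time is that same span. Delta's tank stands at c(reagent) = 0.230 M, so n puts the reagent term there at 0.778 of its value at the charge. Eta's tank stands at 0.327 M, which puts the term at 0.912.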